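The time asked for in the flask, 4.0 h, is ten times the first reading of the north-west run at 0.417 h. Yet that run's left-handed product reads 18.6% there and 18.7% at 3.00 h, a difference inside the scatter of 0.3 percentage points.

common to all: left-handed substrate 0.098 M; right-handed substrate 0.098 M; gas 14 mM (held)
- north-west: free catalyst 49 µM; run made earlier
- south-east: free catalyst 74 µM; run made earlier
- flask: free catalyst 98 µM; time 4.0 h

| run | time / h | left-handed product / % | right-handed product / % |
|---|---|---|---|
| north-west | 0.417 | 18.6 | 6.7 |
| north-west | 1.00 | 18.1 | 6.6 |
| north-west | 2.00 | 18.5 | 6.6 |
| north-west | 3.00 | 18.7 | 6.7 |
| south-east | 0.833 | 25.0 | 9.3 |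
| south-east | 1.50 | 24.9 | 10.0 |
| south-east | 2.50 | 24.8 | 9.9 |
| south-east | 3.00 | 24.7 | 9.8 |

(readings scatter by 0.3 percentage points)

- free catalyst is single-handed; left-handed substrate and right-handed substrate are mirror images of each other, charged as a racemate, each of them at the stated concentration
- the numbers in the tables scatter by 0.3 percentage points (one standard deviation)
- at the start none of the gas is in solution
- an excess is the difference of the two amounts in percent of their sum
- an excess is below zero if the other one leads

1. left-handed product and right-handed product together, in percent of the left-handed substrate and right-handed substrate charged together, at 4.0 h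
2. excess of left-handed product over right-handed product in the product at 4.0 h
3. whether the exchange between left-handed substrate and right-handed substrate keeps pace with the reaction: how far the product's excess at 4.0 h gets from its value without exchange to its value with instant exchange (above 80% keeps pace, below 20% hardly takes part, else lags behind)

I order the flask by three clocks. The fastest is the catalyst's working life, over before the first reading. I replace its falling curve by its mean, a full charge working for a fixed time. Each substrate then decays first order, and the log of charged over remaining substrate grows in proportion to the catalyst charged. A reading counts both substrates together, so a substrate's lost share is twice its product's reading.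

| run | catalyst | left-handed product, mean | right-handed product, mean | left log per catalyst | right log per catalyst | product excess |
|---|---|---|---|---|---|---|
| north-west | 49 µM | 18.5% | 6.65% | 9.41 mM⁻¹ | 2.91 mM⁻¹ | 47.1% |
| south-east | 74 µM | 24.8% | 9.75% | 9.29 mM⁻¹ | 2.93 mM⁻¹ | 43.6% |

The two runs give nearly the same logs per catalyst. Their means are the dose numbers, the log fall of a substrate per catalyst charged: 9.35 mM⁻¹ for left-handed and 2.92 mM⁻¹ for right-handed. Their ratio, the selectivity factor, is 3.20.

The second clock is the exchange. Instant exchange would hold the excess at 52.4%, but the readings give less and fall with loading. So I put the exchange behind the catalyst and leave it out. The third clock is the wait to 4.0 h, on which the product stands still.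

For the flask, with 98 µM, I reckon left-handed product 30.0% and right-handed product 12.4%. That is 42.4% together, with excess 41.3%.

The forecast says 42.4% (41.2% to 43.6%), excess 41.5% (39.5% to 43.5%), exchange: hardly takes part. Its ground is that “the catalyst dies and time no longer matters”.

The flask gives 41.6%, excess 41.8%, and the exchange gets 5.2% of the way: hardly takes part.

    gas ⇌ reagent, rate k1*(csat - [reagent]) (kL = 4.10 min⁻¹)
    reagent + free catalyst → spent catalyst B (k = 9.20 L mol⁻¹ min⁻¹)
    free catalyst → spent catalyst A (k = 0.120 min⁻¹)
    reagent + free catalyst + left-handed substrate → free catalyst + left-handed product (k = 1.80 × 10⁵ L² mol⁻² min⁻¹)
    left-handed substrate ⇌ right-handed substrate (k = 0.00640 min⁻¹)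
    reagent + free catalyst + right-handed substrate → free catalyst + right-handed product (k = 57000 L² mol⁻² min⁻¹)

In the flask at 0.400 h, free catalyst is down to 0.316% of its charge, the rest being 53.9% spent catalyst A and 45.7% spent catalyst B, while the relaxation half-life of the exchange by that step alone is 0.903 h. A neighbour flask is charged with 3.9 × 10⁻⁴ M of free catalyst. The dose numbers give it 82.7% with excess 17.8%. That neighbour flask ends at 79.5%, below the reckoning by more than the forecast's half range, and its excess stands at 22.4%.

Readings and results were generated by integration for substances that don't exist; noise was put on by code.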